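**Plan**
- The retrosynthesis first masks the six phenols as benzyl ethers and cuts the two exocyclic C–C(=O) bonds of the butyryl groups on rings A and D.
- In each of rings A and D, C(CH3)2 and the two oxygenated ring carbons flanking it form a dimethylmalonyl unit; the other three ring atoms are a ketone carbon with its two alpha carbons, one carrying the CH2 link to ring B or C. Cutting the two ring bonds between these halves (four C–C bonds in all) gives dimethylmalonyl dichloride and a ring B–ring C dimer with two 3-oxobutyl arms.
- The dimer is cut at the ArCH2Ar bridge (formaldehyde), at the aryl–CH2 bond of each arm (methyl vinyl ketone) and at the aryl–butyryl bonds (phloroglucinol, butyryl chloride).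
- Forward: rings B and C are acylated and alkylated as monomers, joined by the methylene bridge, benzylated and silylated. Rings A and D then arise together in one flask, are butyrylated at their last CH, and the benzyl ethers are removed.
- Stereochemistry: the target has no stereocentre and no configurationally fixed double bond, so nothing has to be set.

Key step: step 6

Remark on the chemistry: 5 and 7 equilibrate with cyclic hemiketals (2-hydroxy-2-methylchromans) and are drawn in the open keto form; the enolised trione rings of 13 to 16 are drawn as one tautomer, and 14 as one of several interconvertible enol ester regioisomers.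

Step 1
Reactants: 1 phloroglucinol; 2 butyryl chloride
Product: 3 1-(2,4,6-trihydroxyphenyl)butan-1-one
Conditions: AlCl3 (3 equiv), PhNO2, rt to 60 °C; ice/aq. HCl
Reagents that add atoms: none
Why: Friedel–Crafts C-acylation of the very electron-rich arene should stop after one acyl group, because the chelated aryl ketone deactivates the ring.

Step 2
Reactants: 3 1-(2,4,6-trihydroxyphenyl)butan-1-one; 4 methyl vinyl ketone
Product: 5 1-[2,4,6-trihydroxy-3-(3-oxobutyl)phenyl]butan-1-one
Conditions: Et3N (0.2 equiv), MeOH–H2O, 0 °C, 4 added dropwise as the limiting component, then rt; unreacted 3 recycled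
Reagents that add atoms: none
Why: Michael addition of the ambident phloroglucinolate through a free nuclear carbon is favoured in protic medium over the reversible O-addition, as in base-mediated C-alkylation of acylphloroglucinols; the substoichiometric base resides mainly on the more acidic, unalkylated 3, the adduct is partly masked as its cyclic hemiketal, and slow addition of the enone keeps 3 in excess, which together should hold back a second addition.

Step 3
Reactants: 5 1-[2,4,6-trihydroxy-3-(3-oxobutyl)phenyl]butan-1-one (2 equiv); 6 formaldehyde (1 equiv)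
Product: 7 bis[3-butanoyl-2,4,6-trihydroxy-5-(3-oxobutyl)phenyl]methane
Conditions: 37% aq. CH2O, 1% aq. NaOH, 0 °C to rt, short reaction time; dil. HCl
Reagents that add atoms: none
Why: Hydroxymethylation of the only free ring carbon, loss of water to a quinone methide and capture by a second phenolate (the classical formaldehyde coupling of acylphloroglucinols) can only stop at the dimer, since each ring has one open position.

Step 4
Reactants: 7 bis[3-butanoyl-2,4,6-trihydroxy-5-(3-oxobutyl)phenyl]methane
Product: 8 bis[2,4,6-tris(benzyloxy)-3-butanoyl-5-(3-oxobutyl)phenyl]methane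
Conditions: BnBr (9 equiv), K2CO3 (12 equiv), n-Bu4NI (cat.), DMF, 50 °C
Reagents that add atoms: benzyl bromide, BrCc1ccccc1
Why: Williamson etherification in a dipolar aprotic solvent alkylates phenolates at oxygen, and the hemiketals open under base so that all six oxygens should be captured.

Step 5
Reactants: 8 bis[2,4,6-tris(benzyloxy)-3-butanoyl-5-(3-oxobutyl)phenyl]methane
Product: 9 bis{2,4,6-tris(benzyloxy)-3-butanoyl-5-[3-(trimethylsilyloxy)but-3-en-1-yl]phenyl}methane
Conditions: LiN(i-Pr)2 (2.2 equiv) premixed with Me3SiCl (6 equiv), THF, −78 °C; Et3N, cold aq. NaHCO3/pentane; used crude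
Reagents that add atoms: chlorotrimethylsilane, C[Si](C)(C)Cl
Why: Kinetic deprotonation with in situ silyl trapping should take a proton from the unhindered CH3 of each methyl ketone faster than from its CH2 or from the alpha-CH2 of the aryl ketones, which are shielded by two ortho benzyloxy groups.

Step 6
Reactants: 9 bis{2,4,6-tris(benzyloxy)-3-butanoyl-5-[3-(trimethylsilyloxy)but-3-en-1-yl]phenyl}methane; 10 dimethylmalonyl dichloride (3 equiv)
Product: 13 bis{2,4,6-tris(benzyloxy)-3-butanoyl-5-[(2-hydroxy-3,3-dimethyl-4,6-dioxocyclohex-1-en-1-yl)methyl]phenyl}methane, via bis(enol lactone) 11 (not isolated), via bis(diketo ester) 12 (not isolated)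
Conditions: 10, ZnCl2 (0.2 equiv), 2,6-di-tert-butylpyridine (2.5 equiv), CH2Cl2–Et2O, slow addition of 9 at −20 °C, then rt; then NaOMe (12 equiv), MeOH–THF, 0 to 65 °C; dil. HCl
Reagents that add atoms: none
Why: Proposed new method: each terminal enol ether carbon is C-acylated by one acid chloride of 10 (ZnCl2-catalysed acylation of a silyl enol ether, Me3SiCl lost), the enolised 1,3-diketone closes onto the second acid chloride, most likely through oxygen as open-chain ketones do in Effenberger pyranone syntheses, to give enol lactone 11, and methoxide then opens 11 at the lactone carbonyl to diketo ester 12, whose carbanion at the arm CH2 next to the former ketone carbonyl (C6 counted from the ester carbon) attacks the ester in a Dieckmann-type Claisen condensation. The closest known reactions are the Effenberger alpha,alpha'-diacylation of cyclic ketone silyl enol ethers with malonyl dichloride to bicyclo[3.3.1]nonane-2,4,9-triones and the alkoxide cyclisation of 5-oxo esters to cyclohexane-1,3-diones; an open-chain methyl ketone, dimethylmalonyl dichloride and a twofold reaction have not been shown. Rings A and D each close by a 6-(enolendo)-exo-trig C-acylation helped by the gem-dimethyl group, and an arm that already closed through carbon in the first stage is simply carried through as its enolate. No stereocentre is formed. The step needs C- over O-closure, which is secured because lactone, open ester and trione interconvert under methoxide while only the trione is withdrawn as a stabilised enolate (a vinylogous carboxylate), and because the quaternary C(CH3)2 leaves C6 as the only enolisable carbon that can form a six-membered ring with the ester. It also needs one molecule of 10 per arm and clean chemoselectivity: slow addition of 9 to excess 10 prevents bridging, the quaternary carbon of 10 rules out ketene formation, self-condensation and aromatisation, 2,6-di-tert-butylpyridine keeps the HCl released on lactonisation from cleaving unreacted enol ether, and the benzyl ethers and unsilylated aryl ketones stay out of the reaction.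

Step 7
Reactants: 13 bis{2,4,6-tris(benzyloxy)-3-butanoyl-5-[(2-hydroxy-3,3-dimethyl-4,6-dioxocyclohex-1-en-1-yl)methyl]phenyl}methane; 2 butyryl chloride (2.2 equiv)
Product: 15 hexa-O-benzyl ether of the target, via bis(enol butyrate) 14 (not isolated)
Conditions: 2, Et3N (3 equiv), CH2Cl2, 0 °C; then DMAP (0.5 equiv), rt; dil. HCl
Reagents that add atoms: none
Why: O-acylation of each trione enol followed by 4-dimethylaminopyridine-mediated O-to-C acyl migration (Fries-type rearrangement of enol esters of cyclic 1,3-diones) should place the butyryl group on the only ring carbon still bearing hydrogen, where it is held as a chelated, enolised beta-triketone; acylation at the carbon carrying CH2Ar would be non-enolisable and reversible.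

Step 8
Reactants: 15 hexa-O-benzyl ether of the target
Product: 16 bis{3-butanoyl-5-[(5-butanoyl-2,4-dihydroxy-3,3-dimethyl-6-oxocyclohexa-1,4-dien-1-yl)methyl]-2,4,6-trihydroxyphenyl}methane (target)
Conditions: H2 (1 atm), 10% Pd/C, EtOAc–MeOH, rt
Reagents that add atoms: none
Why: Neutral hydrogenolysis of the six aryl benzyl ethers should leave the chelated aryl ketones, the tetrasubstituted enol double bonds and the three methylene bridges untouched.

**Compound list**
1 | phloroglucinol | Oc1cc(O)cc(O)c1 | starting material
2 | butyryl chloride | CCCC(=O)Cl | starting material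
3 | 1-(2,4,6-trihydroxyphenyl)butan-1-one | CCCC(=O)c1c(O)cc(O)cc1O | intermediate
4 | methyl vinyl ketone | CC(=O)C=C | starting material
5 | 1-[2,4,6-trihydroxy-3-(3-oxobutyl)phenyl]butan-1-one | CCCC(=O)c1c(O)cc(O)c(CCC(C)=O)c1O | intermediate
6 | formaldehyde | C=O | starting material
7 | bis[3-butanoyl-2,4,6-trihydroxy-5-(3-oxobutyl)phenyl]methane | CCCC(=O)c1c(O)c(CCC(C)=O)c(O)c(Cc2c(O)c(CCC(C)=O)c(O)c(C(=O)CCC)c2O)c1O | intermediate
8 | bis[2,4,6-tris(benzyloxy)-3-butanoyl-5-(3-oxobutyl)phenyl]methane | CCCC(=O)c1c(OCc2ccccc2)c(CCC(C)=O)c(OCc2ccccc2)c(Cc2c(OCc3ccccc3)c(CCC(C)=O)c(OCc3ccccc3)c(C(=O)CCC)c2OCc2ccccc2)c1OCc1ccccc1 | intermediate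
9 | bis{2,4,6-tris(benzyloxy)-3-butanoyl-5-[3-(trimethylsilyloxy)but-3-en-1-yl]phenyl}methane | CCCC(=O)c1c(OCc2ccccc2)c(CCC(=C)O[Si](C)(C)C)c(OCc2ccccc2)c(Cc2c(OCc3ccccc3)c(CCC(=C)O[Si](C)(C)C)c(OCc3ccccc3)c(C(=O)CCC)c2OCc2ccccc2)c1OCc1ccccc1 | intermediate
10 | dimethylmalonyl dichloride | CC(C)(C(=O)Cl)C(=O)Cl | starting material
11 | bis(enol lactone), formed in the flask in step 6: bis{2,4,6-tris(benzyloxy)-3-butanoyl-5-[2-(3,3-dimethyl-2,4-dioxo-3,4-dihydro-2H-pyran-6-yl)ethyl]phenyl}methane | CCCC(=O)c1c(OCc2ccccc2)c(CCC2=CC(=O)C(C)(C)C(=O)O2)c(OCc2ccccc2)c(Cc2c(OCc3ccccc3)c(CCC3=CC(=O)C(C)(C)C(=O)O3)c(OCc3ccccc3)c(C(=O)CCC)c2OCc2ccccc2)c1OCc1ccccc1 | intermediate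
12 | bis(diketo ester), formed in the flask in step 6: bis[2,4,6-tris(benzyloxy)-3-butanoyl-5-(7-methoxy-6,6-dimethyl-3,5,7-trioxoheptyl)phenyl]methane | CCCC(=O)c1c(OCc2ccccc2)c(CCC(=O)CC(=O)C(C)(C)C(=O)OC)c(OCc2ccccc2)c(Cc2c(OCc3ccccc3)c(CCC(=O)CC(=O)C(C)(C)C(=O)OC)c(OCc3ccccc3)c(C(=O)CCC)c2OCc2ccccc2)c1OCc1ccccc1 | intermediate
13 | bis{2,4,6-tris(benzyloxy)-3-butanoyl-5-[(2-hydroxy-3,3-dimethyl-4,6-dioxocyclohex-1-en-1-yl)methyl]phenyl}methane | CCCC(=O)c1c(OCc2ccccc2)c(CC2=C(O)C(C)(C)C(=O)CC2=O)c(OCc2ccccc2)c(Cc2c(OCc3ccccc3)c(CC3=C(O)C(C)(C)C(=O)CC3=O)c(OCc3ccccc3)c(C(=O)CCC)c2OCc2ccccc2)c1OCc1ccccc1 | intermediate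
14 | bis(enol butyrate), formed in the flask in step 7: bis{2,4,6-tris(benzyloxy)-3-butanoyl-5-[(4-butanoyloxy-2-hydroxy-3,3-dimethyl-6-oxocyclohexa-1,4-dien-1-yl)methyl]phenyl}methane | CCCC(=O)c1c(OCc2ccccc2)c(CC2=C(O)C(C)(C)C(OC(=O)CCC)=CC2=O)c(OCc2ccccc2)c(Cc2c(OCc3ccccc3)c(CC3=C(O)C(C)(C)C(OC(=O)CCC)=CC3=O)c(OCc3ccccc3)c(C(=O)CCC)c2OCc2ccccc2)c1OCc1ccccc1 | intermediate
15 | hexa-O-benzyl ether of the target: bis{2,4,6-tris(benzyloxy)-3-butanoyl-5-[(5-butanoyl-2,4-dihydroxy-3,3-dimethyl-6-oxocyclohexa-1,4-dien-1-yl)methyl]phenyl}methane | CCCC(=O)c1c(OCc2ccccc2)c(CC2=C(O)C(C)(C)C(O)=C(C(=O)CCC)C2=O)c(OCc2ccccc2)c(Cc2c(OCc3ccccc3)c(CC3=C(O)C(C)(C)C(O)=C(C(=O)CCC)C3=O)c(OCc3ccccc3)c(C(=O)CCC)c2OCc2ccccc2)c1OCc1ccccc1 | intermediate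
16 | bis{3-butanoyl-5-[(5-butanoyl-2,4-dihydroxy-3,3-dimethyl-6-oxocyclohexa-1,4-dien-1-yl)methyl]-2,4,6-trihydroxyphenyl}methane | CCCC(=O)C1=C(O)C(C)(C)C(O)=C(Cc2c(O)c(Cc3c(O)c(CC4=C(O)C(C)(C)C(O)=C(C(=O)CCC)C4=O)c(O)c(C(=O)CCC)c3O)c(O)c(C(=O)CCC)c2O)C1=O | target

**Step count:** 8 steps in total. **Longest linear sequence:** 8 steps, from phloroglucinol to the target; two molecules of 5 converge in step 3.

**Steps most likely to fail**

Step 6. The hindered, neopentyl-type acid chloride may acylate the enol ether so slowly that protodesilylation back to 8 takes over, or one molecule of 10 may bridge two arms. In the methoxide stage, retro-Claisen cleavage or attack at the enol carbon of the lactone may outrun the Claisen closure. The fallback sets out from 9 and separates the two C–C bond formations, using known reactions only. ZnCl2-catalysed acylation of the silyl enol ether with the half ester chloride ethyl 3-chloro-2,2-dimethyl-3-oxopropanoate cannot bridge or lactonise and should give the isolable bis(ethyl 2,2-dimethyl-3,5-dioxo ester) F1. Excess LiN(i-Pr)2 in THF (−78 to 0 °C) then forms the 1,3-diketone dianion of each arm, whose terminal carbanion acylates the ester intramolecularly, the ring-closing form of the ester acylation of diketone dianions. Acid work-up brings the route back at 13.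

Step 5. Enolisation may lose site selectivity, with silylation at the internal CH2 of the methyl ketones or at the alpha-CH2 of the aryl butyryl ketones, and the enol ethers may hydrolyse on handling. The fallback sets out from 8 and avoids the enol ether altogether. A crossed Claisen condensation under thermodynamic control with dimethyl dimethylmalonate, a non-enolisable diester, and NaH in refluxing DME acylates methyl ketones at CH3, because only that product is removed as an unhindered diketonate. This gives the bis(diketo ester) 12 in isolable form, which is closed with NaOMe as in the second stage of step 6 and comes back to the route at 13. No new compound is made.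

Step 4. The sixfold etherification may be diverted by C-benzylation with dearomatisation of the fully substituted rings, by base-induced fragmentation and scrambling at the methylene bridge through a quinone methide, or by incomplete alkylation of the hindered chelated hydroxyls. The fallback sets out from 5 and protects before the bridge exists. Benzylation of the monomer (BnBr, K2CO3, DMF) should give 1-[2,4,6-tris(benzyloxy)-3-(3-oxobutyl)phenyl]butan-1-one F2. Two molecules are then joined at the remaining ring carbon, activated by three alkoxy groups, through acid-catalysed Friedel–Crafts condensation with formaldehyde (paraformaldehyde, CF3CO2H cat., CH2Cl2). This comes back to the route at 8.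

**Further compounds**
F1 | step 6 | bis[2,4,6-tris(benzyloxy)-3-butanoyl-5-(7-ethoxy-6,6-dimethyl-3,5,7-trioxoheptyl)phenyl]methane | CCCC(=O)c1c(OCc2ccccc2)c(CCC(=O)CC(=O)C(C)(C)C(=O)OCC)c(OCc2ccccc2)c(Cc2c(OCc3ccccc3)c(CCC(=O)CC(=O)C(C)(C)C(=O)OCC)c(OCc3ccccc3)c(C(=O)CCC)c2OCc2ccccc2)c1OCc1ccccc1
F0 | step 5 | none | none
F2 | step 4 | 1-[2,4,6-tris(benzyloxy)-3-(3-oxobutyl)phenyl]butan-1-one | CCCC(=O)c1c(OCc2ccccc2)cc(OCc2ccccc2)c(CCC(C)=O)c1OCc1ccccc1
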